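The readings stem from a simulated flask for substances that don't exist.

The slowness of a flask can be told as a rate, in fractions of the charge per minute; we read such a rate from the earlier east run and carry it, as an assumption of ours, to a new flask with a smaller charge.

| flask | starting material | gas | remark | time |
|---|---|---|---|---|
| east | 0.38 M | 59 mM (held) | run made earlier |  |
| flask | 0.25 M | 59 mM (held) |  | 20 min |

east run (percent of the starting material charged)

| time / min | tris adduct / % | starting material / % |
|---|---|---|
| 0.333 | 7 | 48 |
| 0.500 | 11 | 31 |
| 0.833 | 22 | 18 |
| 1.33 | 38 | 4 |
| 2.50 | 20 | 3 |
| 4.00 | 3 | 2 |

(each reading ± 1.5 percentage points)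

1. time, not beyond 20 min, at which the flask holds most tris adduct
2. the amount of tris adduct, in percent of the starting material charged, at that time
3. earliest time at which at least nineteen twentieths of that best amount are there, in min
4. latest time at which they still are, in min

- what was read earlier has a scatter of 1.5 percentage points, one standard deviation
- at the start none of the gas is in solution

East shows 48% of the starting material at 0.333 min, so we reckon a start rate of 2.20 min⁻¹, a reading with its scatter. Taking the fall as pseudo-first-order, we carry its half-life, 0.314 min, the time in which the starting material loses half of what it still holds. Each half-life slows the rate by a factor of 2, so by 1.33 min, which is 4.23 half-lives in, the east rate has slowed by a factor of 18.8, which leaves 5.32% of the charge against a reading of 4%. Tris adduct reads its highest in east at that point, 38%, and we take this as our rule: the peak comes 4.23 half-lives in. The gas is held the same, and we treat the smaller charge as a correction and set it to zero, an assumption one run cannot test, and commit for the flask to a peak near 1.33 min at about 38%.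

The forecast puts the peak of the flask later than ours, at 1.45 min with 40% and a band from 1.28 min to 1.7 min, holding that “the percentage profile should not depend on the charge”.

The flask peaks at 1.31 min with 37.6%, and its band runs from 1.07 min to 1.57 min.

    2 starting material → homo dimer (k = 0.0196 L mol⁻¹ s⁻¹)
    gas ⇌ partner, rate k2*(csat - [partner]) (kL = 0.436 s⁻¹)
    partner + first product → double product (k = 0.863 L mol⁻¹ s⁻¹)
    partner + double product → tris adduct (k = 4.29 L mol⁻¹ s⁻¹)
    starting material + partner → first product (k = 0.892 L mol⁻¹ s⁻¹)
    partner + tris adduct → tetra adduct (k = 0.393 L mol⁻¹ s⁻¹)

That peak lies 4.17 of our half-lives into the flask, where our rate leaves 5.60% of the starting material and the flask holds 4.77%. Earlier, at 0.853 min, the flask still makes tris adduct 2.13 times faster than it uses it up. In the neighbour flask with 1.0 M of starting material, our half-life carried unchanged points again to 38% near 1.33 min; the computed best there is 24.2%, with 45.2% homo dimer and 54.8% tetra adduct at 20.0 min.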